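Ring A = the 4-hydroxy-3,5-dimethoxyphenyl ring, ring B = the benzoic acid ring, C1 = ketone carbon, C2 = stereocentre, C3 = CH2OH carbon. The target comes from its dibenzyl derivative (benzyl ether on ring A, benzyl ester on ring B) by hydrogenolysis.
The C1=O group is carried as C1=CH2 and revealed by ozonolysis; at the alkene level C2 is an allylic ether with no acidic hydrogen, so the labile α-aryloxy ketone stereocentre exists only in the last two neutral steps.
Key disconnection: the bond from the ring A ipso carbon to C1, made by carbopalladation of buta-2,3-dien-1-ol with the ring A aryl iodide; in the same flask the resulting racemic vinyl oxirane/π-allyl palladium alkoxide is opened at C2 by the ring B phenol under a chiral ligand (stereoconvergent; sets the C2–O bond and the only stereocentre).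
Enabling feature: C1 (sp2, bound to ring A), C2 (carrying the O–ring B ether) and C3 (CH2OH), with C1=O read as C1=CH2, form a 2-aryl allyl unit with oxygen on two adjacent carbons, which is what a 2-aryl π-allyl palladium complex with a CH2O arm delivers.
Ring order: both benzene rings are bought (4-bromo-2,6-dimethoxyphenol for ring A, syringic acid for ring B); the only ring formed is the transient oxirane of the key step, opened again in the same operation.

Key step: step 4

Assumption: the (S,S) antipode of the DACH-phenyl ligand, N,N'-[(1S,2S)-cyclohexane-1,2-diyl]bis[2-(diphenylphosphanyl)benzamide], is taken to give the (2R) allylic ether in the key step; should the sense of induction prove opposite, the (R,R) antipode is used with no other change.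

Step 1
Reactants: 1 syringic acid (4-hydroxy-3,5-dimethoxybenzoic acid)
Product: 2 benzyl 4-hydroxy-3,5-dimethoxybenzoate (benzyl syringate, ring B fragment)
Conditions: BnBr (1.05 equiv), KHCO3, DMF, 40 °C
Reagents that add atoms: benzyl bromide, BrCc1ccccc1
Why: SN2 O-alkylation of the carboxylate, in which KHCO3 deprotonates only the carboxylic acid, so the less acidic, doubly ortho-substituted phenol should stay free for step 4.

Step 2
Reactants: 3 4-bromo-2,6-dimethoxyphenol
Product: 4 2-(benzyloxy)-5-bromo-1,3-dimethoxybenzene
Conditions: BnBr, K2CO3, DMF, 60 °C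
Reagents that add atoms: benzyl bromide, BrCc1ccccc1
Why: Williamson ether synthesis on the phenoxide, which masks the ring A phenol so that it cannot compete as an oxygen nucleophile in step 4.

Step 3
Reactants: 4 2-(benzyloxy)-5-bromo-1,3-dimethoxybenzene
Product: 5 2-(benzyloxy)-5-iodo-1,3-dimethoxybenzene (ring A fragment)
Conditions: NaI (2 equiv), CuI (5 mol %), trans-N,N'-dimethylcyclohexane-1,2-diamine (10 mol %), 1,4-dioxane, 110 °C
Reagents that add atoms: sodium iodide, [Na+].[I-]
Why: Copper-catalysed aromatic Finkelstein halogen exchange, which should turn the electron-rich bromide into the iodide that adds oxidatively to zerovalent palladium under the mild conditions of step 4, the ethers being inert.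

Step 4
Reactants: 5 2-(benzyloxy)-5-iodo-1,3-dimethoxybenzene, 6 buta-2,3-dien-1-ol, 2 benzyl 4-hydroxy-3,5-dimethoxybenzoate
Product: 8 benzyl 4-{[(2R)-3-[4-(benzyloxy)-3,5-dimethoxyphenyl]-1-hydroxybut-3-en-2-yl]oxy}-3,5-dimethoxybenzoate, via racemic aryl vinyl oxirane 7 (not isolated)
Conditions: Pd2(dba)3·CHCl3 (2.5 mol %), (S,S)-DACH-phenyl ligand (7.5 mol %), Cs2CO3 (1.1 equiv), THF, 50 °C; then 2, CH2Cl2, 0 °C to rt
Reagents that add atoms: none
Why: Proposed new method: zerovalent palladium inserts into the C–I bond of 5 and the aryl group is transferred to the central carbon of allene 6 (carbopalladation), which forms the bond from the ring A ipso carbon to C1 and a 2-aryl π-allyl palladium complex whose alkoxide arm closes reversibly to the racemic oxirane 7. The same chiral catalyst re-ionises 7, the diastereomeric π-allyl complexes interconvert by π–σ–π exchange at the unsubstituted CH2 terminus, and phenol 2, deprotonated by and hydrogen-bonded to the alkoxide, attacks C2, so both enantiomers of 7 should be funnelled into one ether (dynamic kinetic asymmetric transformation). The closest known reaction types are the palladium-catalysed coupling–cyclisation of 2,3-allenols with aryl iodides to vinyl oxiranes and the Tsuji–Trost-type dynamic kinetic asymmetric opening of vinyl oxiranes by O–H and N–H pronucleophiles with this ligand class; new is their merger under one chiral catalyst on a 2-aryl allyl unit. The only ring closed is the transient oxirane (3-exo attack of the alkoxide on the allyl terminus), which is opened again in the same flask. The C2 stereocentre is set under catalyst control by the ligand, the substrate being achiral or racemic at every stage. The step needs aryl transfer to the central allene carbon, which is the normal regiochemistry of allene carbopalladation, and attack at the branched C2 instead of the CH2 terminus, which the alkoxide-directed delivery of the acidic di-ortho-methoxy phenol and the ligand pocket should secure; the reaction is stopped when 7 is consumed so that re-ionisation of the allylic aryl ether does not erode either selectivity.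

Step 5
Reactants: 8 benzyl 4-{[(2R)-3-[4-(benzyloxy)-3,5-dimethoxyphenyl]-1-hydroxybut-3-en-2-yl]oxy}-3,5-dimethoxybenzoate
Product: 9 benzyl 4-{[(2S)-1-[4-(benzyloxy)-3,5-dimethoxyphenyl]-3-hydroxy-1-oxopropan-2-yl]oxy}-3,5-dimethoxybenzoate
Conditions: O3, CH2Cl2/MeOH, −78 °C (Sudan Red 7B end point); then Me2S, −78 °C to rt
Reagents that add atoms: ozone, [O-][O+]=O
Why: Ozonolysis with reductive work-up should cleave the 1,1-disubstituted styrene-type alkene much faster than ozone attacks the alkoxy arenes or benzyl groups, unmasking the C1 ketone at low temperature under neutral conditions so that C2 is untouched in space (its descriptor changes from R to S only because C1 now outranks C3).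

Step 6
Reactants: 9 benzyl 4-{[(2S)-1-[4-(benzyloxy)-3,5-dimethoxyphenyl]-3-hydroxy-1-oxopropan-2-yl]oxy}-3,5-dimethoxybenzoate
Product: 10 4-{[(2S)-3-hydroxy-1-(4-hydroxy-3,5-dimethoxyphenyl)-1-oxopropan-2-yl]oxy}-3,5-dimethoxybenzoic acid (target)
Conditions: H2 (1 atm), 10% Pd/C, EtOAc, rt
Reagents that add atoms: none
Why: Heterogeneous catalytic hydrogenolysis should remove the benzyl ester and the phenolic benzyl ether (two equivalents of toluene) under neutral conditions, avoiding the base- or acid-induced epimerisation, retro-aldol cleavage and elimination open to the β-hydroxy-α-aryloxy ketone, while the electron-rich aryl ketone is reduced far more slowly.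

Compound list
1 | syringic acid (4-hydroxy-3,5-dimethoxybenzoic acid) | COc1cc(C(=O)O)cc(OC)c1O | starting material
2 | benzyl 4-hydroxy-3,5-dimethoxybenzoate | COc1cc(C(=O)OCc2ccccc2)cc(OC)c1O | intermediate
3 | 4-bromo-2,6-dimethoxyphenol | COc1cc(Br)cc(OC)c1O | starting material
4 | 2-(benzyloxy)-5-bromo-1,3-dimethoxybenzene | COc1cc(Br)cc(OC)c1OCc1ccccc1 | intermediate
5 | 2-(benzyloxy)-5-iodo-1,3-dimethoxybenzene | COc1cc(I)cc(OC)c1OCc1ccccc1 | intermediate
6 | buta-2,3-dien-1-ol | C=C=CCO | starting material
7 | racemic 2-{1-[4-(benzyloxy)-3,5-dimethoxyphenyl]ethenyl}oxirane | C=C(c1cc(OC)c(OCc2ccccc2)c(OC)c1)C1CO1 | intermediate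
8 | benzyl 4-{[(2R)-3-[4-(benzyloxy)-3,5-dimethoxyphenyl]-1-hydroxybut-3-en-2-yl]oxy}-3,5-dimethoxybenzoate | C=C(c1cc(OC)c(OCc2ccccc2)c(OC)c1)[C@H](CO)Oc1c(OC)cc(C(=O)OCc2ccccc2)cc1OC | intermediate
9 | benzyl 4-{[(2S)-1-[4-(benzyloxy)-3,5-dimethoxyphenyl]-3-hydroxy-1-oxopropan-2-yl]oxy}-3,5-dimethoxybenzoate | COc1cc(C(=O)[C@H](CO)Oc2c(OC)cc(C(=O)OCc3ccccc3)cc2OC)cc(OC)c1OCc1ccccc1 | intermediate
10 | 4-{[(2S)-3-hydroxy-1-(4-hydroxy-3,5-dimethoxyphenyl)-1-oxopropan-2-yl]oxy}-3,5-dimethoxybenzoic acid | COc1cc(C(=O)[C@H](CO)Oc2c(OC)cc(C(=O)O)cc2OC)cc(OC)c1O | target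

Total step count: 6. Longest linear sequence: 5 steps (3 → 4 → 5 → 8 → 9 → 10); step 1 is a one-step side branch that joins in step 4.

Steps most likely to fail

Step 4 (proposed new method). The phenoxide may attack the unsubstituted allyl terminus and give the linear ether. The π-allyl alkoxide may isomerise to an enal by β-hydride elimination before the phenol is added. The allylic aryl ether may re-ionise and lose enantiopurity. The fallback uses only known chemistry, sets out from 2 and 5 and comes back to the route at 10. Commercial (2R)-3-(benzyloxy)-2-hydroxypropanoic acid is coupled with MeNHOMe·HCl (EDC·HCl, HOBt, iPr2NEt, CH2Cl2) to (2R)-3-(benzyloxy)-2-hydroxy-N-methoxy-N-methylpropanamide F1. A Mitsunobu reaction of F1 with 2 (PPh3, DIAD, toluene, 0 °C to rt) should give, with inversion at C2, benzyl 4-{[(2S)-3-(benzyloxy)-1-[methoxy(methyl)amino]-1-oxopropan-2-yl]oxy}-3,5-dimethoxybenzoate F2. Iodine–magnesium exchange on 5 (iPrMgCl·LiCl, THF, −20 °C) gives [4-(benzyloxy)-3,5-dimethoxyphenyl]magnesium chloride F3. F3 is added to F2 at −40 °C, where the chelated tetrahedral intermediate protects the stereocentre and the electron-rich ring B benzyl ester should react too slowly to interfere. This forms the same bond between ring A and C1 and gives benzyl 4-{[(2S)-3-(benzyloxy)-1-[4-(benzyloxy)-3,5-dimethoxyphenyl]-1-oxopropan-2-yl]oxy}-3,5-dimethoxybenzoate F4. Hydrogenolysis of the three benzyl groups of F4 (H2, 10% Pd/C, EtOAc, rt) then gives 10.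

Step 5. Ozone may oxidise the electron-rich alkoxy arenes or the benzylic positions before the alkene is consumed, and peroxidic intermediates may survive the work-up. The fallback sets out from 8 and comes back at 9 without ozone. Dihydroxylation of the alkene (K2OsO4·2H2O cat., N-methylmorpholine N-oxide, acetone/H2O, rt) should give benzyl 4-{[(2S)-3-[4-(benzyloxy)-3,5-dimethoxyphenyl]-1,3,4-trihydroxybutan-2-yl]oxy}-3,5-dimethoxybenzoate F5, as a mixture of epimers at the new tertiary carbinol. Glycol cleavage of its only vicinal diol (NaIO4, THF/H2O, pH 7 buffer, 0 °C) then gives 9.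

Step 6. Hydrogenolytic cleavage of the C2–O aryl ether bond next to the ketone, or reduction of the aryl ketone, may compete with debenzylation. The fallback sets out from 9 and comes back at 10 by non-reductive debenzylation. BCl3 with pentamethylbenzene as cation scavenger (CH2Cl2, −78 °C, then MeOH quench) should cleave the benzyl aryl ether and the benzyl ester by benzyl cation transfer. The methyl ethers and the ketone are left alone, and no new intermediate is formed.

Further compounds
F1 | step 4 | (2R)-3-(benzyloxy)-2-hydroxy-N-methoxy-N-methylpropanamide | CON(C)C(=O)[C@@H](COCc1ccccc1)O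
F2 | step 4 | benzyl 4-{[(2S)-3-(benzyloxy)-1-[methoxy(methyl)amino]-1-oxopropan-2-yl]oxy}-3,5-dimethoxybenzoate | CON(C)C(=O)[C@H](COCc1ccccc1)Oc1c(OC)cc(C(=O)OCc2ccccc2)cc1OC
F3 | step 4 | [4-(benzyloxy)-3,5-dimethoxyphenyl]magnesium chloride | COc1cc([Mg]Cl)cc(OC)c1OCc1ccccc1
F4 | step 4 | benzyl 4-{[(2S)-3-(benzyloxy)-1-[4-(benzyloxy)-3,5-dimethoxyphenyl]-1-oxopropan-2-yl]oxy}-3,5-dimethoxybenzoate | COc1cc(C(=O)[C@H](COCc2ccccc2)Oc2c(OC)cc(C(=O)OCc3ccccc3)cc2OC)cc(OC)c1OCc1ccccc1
F5 | step 5 | benzyl 4-{[(2S)-3-[4-(benzyloxy)-3,5-dimethoxyphenyl]-1,3,4-trihydroxybutan-2-yl]oxy}-3,5-dimethoxybenzoate | OCC(O)(c1cc(OC)c(OCc2ccccc2)c(OC)c1)[C@H](CO)Oc1c(OC)cc(C(=O)OCc2ccccc2)cc1OC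
F0 | step 6 | none | none
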